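**Strategy**

Ring B is built last, around the diaryl ether oxygen, so the hindered ether never has to be forged between two finished arenes. The exploited feature is that ring B is a fully substituted resorcinol whose O-bearing carbons flank the C-methyl carbon in an acetate-type alternation, and that it is fused to the five-membered lactone, whose O–CH2 ester bond can tether an open chain. One base-mediated operation closes the butenolide (ring-fusion C=C) and then the benzene ring (C–C bond to the ether-bearing carbon), giving the phthalide diaryl ether. The precursor is the acyclic mixed 2-methyl-3-oxoglutarate ester of a ring A aryloxy-hydroxyacetone, with ring A carrying a tert-butyl ester.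

Key step: step 10

Remark: the lactol carbon is R as drawn; because a 3-hydroxyphthalide can epimerize by opening to the formyl acid, it is created in the last step and is assumed to hold its configuration only under base-free, weakly acidic handling.
Remark: monomethyl methylmalonate (12) is assumed to be purchasable as the racemate (otherwise one half-saponification of dimethyl methylmalonate is added); its stereocentre disappears in step 10.
Remark: depsidone numbering used for 21–23: C1 = phthalide CH2 or CH(OH), C3 = phthalide C=O, C7 = depsidone C=O, O6 and O12 = ring oxygens of the seven-membered ring.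

**Route**

Step 1
Reactants: 1 3,4,5-trimethoxytoluene
Product: 3 2,3,4-trimethoxy-6-methylbenzaldehyde, via iminium salt 2 (not isolated)
Conditions: POCl3 (1.5 equiv), DMF, 0 to 70 °C; then H2O, 50 °C
Reagents that add atoms: N,N-dimethylformamide CN(C)C=O; water O
Why: Vilsmeier–Haack formylation; the two free ring positions are equivalent and each is activated by an ortho and a para methoxy group, so a single aldehyde should form.

Step 2
Reactants: 3 2,3,4-trimethoxy-6-methylbenzaldehyde
Product: 4 2,3-dihydroxy-4-methoxy-6-methylbenzaldehyde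
Conditions: BCl3 (3 equiv), CH2Cl2, −10 °C to rt; then H2O
Reagents that add atoms: none
Why: Chelation-directed Lewis acid cleavage of aryl methyl ethers: boron held by the formyl oxygen removes the ortho methyl, the aryloxyboron chloride so formed reaches only the neighbouring methoxy group, and the methoxy para to the aldehyde has no such anchor and should remain.

Step 3
Reactants: 4 2,3-dihydroxy-4-methoxy-6-methylbenzaldehyde
Product: 5 3-(benzyloxy)-2-hydroxy-4-methoxy-6-methylbenzaldehyde
Conditions: NaH (2.1 equiv), DMSO, rt; then BnBr (1.0 equiv), rt; then dilute HCl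
Reagents that add atoms: benzyl bromide BrCc1ccccc1
Why: Williamson etherification of the dianion, in which the C3 phenoxide is not conjugated with the formyl group and is therefore the more nucleophilic oxygen, while the C2 phenoxide stays chelated and unreactive.

Step 4
Reactants: 5 3-(benzyloxy)-2-hydroxy-4-methoxy-6-methylbenzaldehyde
Product: 6 3-(benzyloxy)-2-hydroxy-4-methoxy-6-methylbenzoic acid
Conditions: NaClO2, NaH2PO4, 2-methyl-2-butene (20 equiv), t-BuOH/THF/H2O, 0 °C to rt
Reagents that add atoms: NaClO2 (sodium chlorite) [Na+].[O-]Cl=O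
Why: Pinnick oxidation, with the alkene in large excess to trap hypochlorous acid before it can chlorinate the electron-rich ring position para to the free phenol.

Step 5
Reactants: 6 3-(benzyloxy)-2-hydroxy-4-methoxy-6-methylbenzoic acid
Product: 7 tert-butyl 3-(benzyloxy)-2-hydroxy-4-methoxy-6-methylbenzoate
Conditions: O-tert-butyl-N,N'-diisopropylisourea (3 equiv), CH2Cl2, rt
Reagents that add atoms: O-tert-butyl-N,N'-diisopropylisourea CC(C)NC(=NC(C)C)OC(C)(C)C
Why: Isourea esterification, in which the acid protonates the reagent and the carboxylate oxygen captures the tert-butyl group, so the hindered carbonyl carbon is never attacked and the less acidic phenol does not react.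

Step 6
Reactants: 7 tert-butyl 3-(benzyloxy)-2-hydroxy-4-methoxy-6-methylbenzoate; 8 1,3-dichloroacetone
Product: 9 tert-butyl 3-(benzyloxy)-2-(3-chloro-2-oxopropoxy)-4-methoxy-6-methylbenzoate
Conditions: K2CO3 (1.5 equiv), 8 (5 equiv), acetone, 45 °C
Reagents that add atoms: none
Why: Williamson alkylation of the phenoxide by a carbonyl-activated primary chloride, with the dihalide in excess against double displacement and the bulky tert-butyl ester preventing closure of the ketone enolate onto the ester.

Step 7
Reactants: 9 tert-butyl 3-(benzyloxy)-2-(3-chloro-2-oxopropoxy)-4-methoxy-6-methylbenzoate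
Product: 11 tert-butyl 3-(benzyloxy)-2-(3-hydroxy-2-oxopropoxy)-4-methoxy-6-methylbenzoate, via formate ester 10 (not isolated)
Conditions: HCO2K (3 equiv), NaI (10 mol %), MeOH, 60 °C
Reagents that add atoms: HCO2K (potassium formate) [K+].[O-]C=O
Why: SN2 displacement of the α-keto chloride by formate followed by methanolysis of the formate ester in the same pot, which frees the primary alcohol without hydroxide and so spares the ketone and the ester.

Step 8
Reactants: 12 monomethyl methylmalonate (3-methoxy-2-methyl-3-oxopropanoic acid, racemic); 13 Meldrum's acid (2,2-dimethyl-1,3-dioxane-4,6-dione)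
Product: 14 methyl 3-(2,2-dimethyl-4,6-dioxo-1,3-dioxan-5-ylidene)-3-hydroxy-2-methylpropanoate (racemic)
Conditions: DCC (1.1 equiv), DMAP (1.5 equiv), CH2Cl2, 0 °C to rt; cold aqueous KHSO4 wash
Reagents that add atoms: none
Why: Carbodiimide-mediated C-acylation of Meldrum's acid, the first stage of the Meldrum's acid route to β-keto esters, giving the acyl compound as its stabilized enol.

Step 9
Reactants: 11 tert-butyl 3-(benzyloxy)-2-(3-hydroxy-2-oxopropoxy)-4-methoxy-6-methylbenzoate; 14 acyl Meldrum's acid
Product: 16 1-methyl 5-{3-[2-(benzyloxy)-6-(tert-butoxycarbonyl)-3-methoxy-5-methylphenoxy]-2-oxopropyl} 2-methyl-3-oxopentanedioate (racemic), via acylketene 15 (not isolated)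
Conditions: toluene, 90 °C
Reagents that add atoms: none
Why: Thermal fragmentation of the acyl Meldrum's acid to acetone, CO2 and an acylketene that the primary alcohol traps, which assembles the base-sensitive chain regiospecifically under neutral conditions.

Step 10
Reactants: 16 mixed 2-methyl-3-oxoglutarate ester
Product: 18 tert-butyl 3-(benzyloxy)-2-[(5,7-dihydroxy-6-methyl-1-oxo-1,3-dihydro-2-benzofuran-4-yl)oxy]-4-methoxy-6-methylbenzoate, via acylbutenolide 17 (not isolated)
Conditions: Cs2CO3 (3 equiv), MeCN (0.02 M), argon, rt then 60 °C; then dilute HCl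
Reagents that add atoms: none
Why: Proposed new method: carbonate deprotonates the CH2 between the chain ketone and the acyloxy ester, the enolate adds to the aryloxymethyl ketone in a 5-(enolexo)-exo-trig aldol closure, and loss of water gives acylbutenolide 17 with the future ring-fusion C=C; the aryloxy-bearing CH2 is then the γ-position of an alkylidene 1,3-dicarbonyl, and its dienolate carbon attacks the terminal methyl ester in a 6-(enolendo)-exo-trig Dieckmann closure, after which loss of methoxide and enolization of the cyclohexenedione give the aromatic resorcinol. The closest known reaction types are the base-mediated Knoevenagel cyclization of acyloin β-ketoesters to 3-acylbutenolides and the Claisen or Dieckmann aromatization of polyketide-type oxo esters to resorcinols; their combination on an aryloxymethyl ketone, with a vinylogous carbanion as the Dieckmann donor, has no direct precedent. No stereocentre is formed, and the single sp3 methine of 16, used as a mixture of configurations and tautomers, becomes the C-methyl arene carbon. The step needs chemoselectivity among four acidic sites and five carbonyl acceptors: only the five-ring aldol can dehydrate, every other first closure is seven-membered or reversible, and afterwards the ring CH2 of the butenolide cannot cyclize without a bridgehead alkene, so the exocyclic aryloxymethylene should be the only productive donor. The ring A ester is a tert-butyl ester flanked by two ortho substituents, which should shut off the competing five-ring closure to a benzofuran-3-one, and irreversible aromatization should drain the reversible equilibria toward 18.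

Step 11
Reactants: 18 phthalide diaryl ether tert-butyl ester
Product: 21 11-(benzyloxy)-4-hydroxy-10-methoxy-5,8-dimethyl-1H-isobenzofuro[4,5-b][1,4]benzodioxepine-3,7-dione, via carboxylic acid 19 (not isolated), via mixed trifluoroacetic anhydride 20 (not isolated)
Conditions: TFA/CH2Cl2 (1:4), 0 °C to rt; concentrate; then TFAA (3 equiv), toluene, rt; aqueous NaHCO3 wash
Reagents that add atoms: none
Why: Acidolysis of the tert-butyl ester followed by lactonization through the mixed anhydride, in which only the ring B hydroxyl ortho to the ether oxygen can reach the activated carboxyl (seven-membered ring), while the other hydroxyl is hydrogen-bonded to the phthalide carbonyl and at most forms a trifluoroacetate that the bicarbonate wash cleaves.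

Step 12
Reactants: 21 O-benzyl depsidone
Product: 22 4,11-dihydroxy-10-methoxy-5,8-dimethyl-1H-isobenzofuro[4,5-b][1,4]benzodioxepine-3,7-dione
Conditions: H2 (1 atm), 10% Pd/C, EtOAc, rt
Reagents that add atoms: none
Why: Hydrogenolysis of the benzyl aryl ether under neutral, low-pressure conditions that should leave the phthalide and the depsidone aryl ester untouched.

Step 13
Reactants: 22 deoxy depsidone
Product: 23 (1R)-1,4,11-trihydroxy-10-methoxy-5,8-dimethyl-1H-isobenzofuro[4,5-b][1,4]benzodioxepine-3,7-dione
Conditions: recombinant unspecific peroxygenase (variant chosen from a panel for the R product), H2O2 (1.2 equiv, syringe pump), ascorbic acid, potassium phosphate buffer pH 6.0 with 20% acetone, 20 °C; extraction at pH 5 without base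
Reagents that add atoms: hydrogen peroxide OO
Why: Proposed new method: the oxo-iron porphyrin radical cation of the heme-thiolate enzyme should abstract one enantiotopic hydrogen of the phthalide CH2 (the weakest C–H bond, benzylic and α to the lactone oxygen) and return OH to the same face by oxygen rebound with retention, so the R configuration is set by the active site presenting the pro-S hydrogen, and the closest known reaction types are peroxygenase benzylic hydroxylation of alkylbenzenes to enantioenriched alcohols and peroxygenase α-hydroxylation of ethers to hemiacetals.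

**Compound list**

1 | 3,4,5-trimethoxytoluene | COc1cc(C)cc(OC)c1OC | starting material
2 | N,N-dimethyl(2,3,4-trimethoxy-6-methylbenzylidene)iminium dichlorophosphate | COc1cc(C)c(C=[N+](C)C)c(OC)c1OC.[O-]P(=O)(Cl)Cl | intermediate
3 | 2,3,4-trimethoxy-6-methylbenzaldehyde | COc1cc(C)c(C=O)c(OC)c1OC | intermediate
4 | 2,3-dihydroxy-4-methoxy-6-methylbenzaldehyde | COc1cc(C)c(C=O)c(O)c1O | intermediate
5 | 3-(benzyloxy)-2-hydroxy-4-methoxy-6-methylbenzaldehyde | COc1cc(C)c(C=O)c(O)c1OCc1ccccc1 | intermediate
6 | 3-(benzyloxy)-2-hydroxy-4-methoxy-6-methylbenzoic acid | COc1cc(C)c(C(=O)O)c(O)c1OCc1ccccc1 | intermediate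
7 | tert-butyl 3-(benzyloxy)-2-hydroxy-4-methoxy-6-methylbenzoate | COc1cc(C)c(C(=O)OC(C)(C)C)c(O)c1OCc1ccccc1 | intermediate
8 | 1,3-dichloroacetone | ClCC(=O)CCl | starting material
9 | tert-butyl 3-(benzyloxy)-2-(3-chloro-2-oxopropoxy)-4-methoxy-6-methylbenzoate | COc1cc(C)c(C(=O)OC(C)(C)C)c(OCC(=O)CCl)c1OCc1ccccc1 | intermediate
10 | tert-butyl 3-(benzyloxy)-2-[3-(formyloxy)-2-oxopropoxy]-4-methoxy-6-methylbenzoate | COc1cc(C)c(C(=O)OC(C)(C)C)c(OCC(=O)COC=O)c1OCc1ccccc1 | intermediate
11 | tert-butyl 3-(benzyloxy)-2-(3-hydroxy-2-oxopropoxy)-4-methoxy-6-methylbenzoate | COc1cc(C)c(C(=O)OC(C)(C)C)c(OCC(=O)CO)c1OCc1ccccc1 | intermediate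
12 | monomethyl methylmalonate (3-methoxy-2-methyl-3-oxopropanoic acid, racemic) | COC(=O)C(C)C(=O)O | starting material
13 | Meldrum's acid (2,2-dimethyl-1,3-dioxane-4,6-dione) | CC1(C)OC(=O)CC(=O)O1 | starting material
14 | methyl 3-(2,2-dimethyl-4,6-dioxo-1,3-dioxan-5-ylidene)-3-hydroxy-2-methylpropanoate (racemic) | COC(=O)C(C)C(O)=C1C(=O)OC(C)(C)OC1=O | intermediate
15 | methyl 2-methyl-3,5-dioxopent-4-enoate (acylketene, racemic) | COC(=O)C(C)C(=O)C=C=O | intermediate
16 | 1-methyl 5-{3-[2-(benzyloxy)-6-(tert-butoxycarbonyl)-3-methoxy-5-methylphenoxy]-2-oxopropyl} 2-methyl-3-oxopentanedioate (racemic) | COC(=O)C(C)C(=O)CC(=O)OCC(=O)COc1c(C(=O)OC(C)(C)C)c(C)cc(OC)c1OCc1ccccc1 | intermediate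
17 | methyl 3-(4-{[2-(benzyloxy)-6-(tert-butoxycarbonyl)-3-methoxy-5-methylphenoxy]methyl}-2-oxo-2,5-dihydrofuran-3-yl)-2-methyl-3-oxopropanoate (racemic) | COC(=O)C(C)C(=O)C1=C(COc2c(C(=O)OC(C)(C)C)c(C)cc(OC)c2OCc2ccccc2)COC1=O | intermediate
18 | tert-butyl 3-(benzyloxy)-2-[(5,7-dihydroxy-6-methyl-1-oxo-1,3-dihydro-2-benzofuran-4-yl)oxy]-4-methoxy-6-methylbenzoate | CC(C)(C)OC(=O)c1c(C)cc(OC)c(OCc2ccccc2)c1Oc1c(O)c(C)c(O)c2c1COC2=O | intermediate
19 | 3-(benzyloxy)-2-[(5,7-dihydroxy-6-methyl-1-oxo-1,3-dihydro-2-benzofuran-4-yl)oxy]-4-methoxy-6-methylbenzoic acid | OC(=O)c1c(C)cc(OC)c(OCc2ccccc2)c1Oc1c(O)c(C)c(O)c2c1COC2=O | intermediate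
20 | mixed anhydride of 19 with trifluoroacetic acid | O=C(OC(=O)C(F)(F)F)c1c(C)cc(OC)c(OCc2ccccc2)c1Oc1c(O)c(C)c(O)c2c1COC2=O | intermediate
21 | 11-(benzyloxy)-4-hydroxy-10-methoxy-5,8-dimethyl-1H-isobenzofuro[4,5-b][1,4]benzodioxepine-3,7-dione (depsidone: ring A carboxyl esterified by the ring B oxygen ortho to the ether oxygen) | COc1cc(C)c2c(c1OCc1ccccc1)Oc1c(c(C)c(O)c3c1COC3=O)OC2=O | intermediate
22 | 4,11-dihydroxy-10-methoxy-5,8-dimethyl-1H-isobenzofuro[4,5-b][1,4]benzodioxepine-3,7-dione | COc1cc(C)c2c(c1O)Oc1c(c(C)c(O)c3c1COC3=O)OC2=O | intermediate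
23 | (1R)-1,4,11-trihydroxy-10-methoxy-5,8-dimethyl-1H-isobenzofuro[4,5-b][1,4]benzodioxepine-3,7-dione (R at the lactol carbon) | COc1cc(C)c2c(c1O)Oc1c(c(C)c(O)c3c1[C@H](O)OC3=O)OC2=O | target

**Step count**

Total: 13 steps. Longest linear sequence: 12 steps (steps 1–7 and 9–13 from 1); step 8 is a one-step branch.

**Steps most likely to fail**

1. Step 10. After the first closure the cascade may stall: the β-ketoester that must accept the carbanion is itself enolized under the same base, so C-acylation may be slow and intermolecular Claisen or Michael pathways may take over. The fallback is a Diels–Alder benzannulation (known chemistry) that sets out from 7 and comes back at 18.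
 - Methyl 2-methylacetoacetate is brominated (Br2, CHCl3, with acid-mediated migration of bromine to the terminal carbon) to methyl 4-bromo-2-methyl-3-oxobutanoate F1.
 - Williamson alkylation of 7 with it (K2CO3, acetone) gives methyl 4-[2-(benzyloxy)-6-(tert-butoxycarbonyl)-3-methoxy-5-methylphenoxy]-2-methyl-3-oxobutanoate F2.
 - Two-stage silylation (Et3N, TMSCl; then LDA, TMSCl, THF, −78 °C) gives the 4-aryloxy-1-methoxy-2-methyl-1,3-bis(trimethylsilyloxy)buta-1,3-diene F3.
 - Diels–Alder reaction with methyl 4-(tert-butyldimethylsilyloxy)but-2-ynoate (toluene, 80–110 °C) should join the aryloxy-bearing diene terminus to the alkyne carbon β to the ester. Aromatization by loss of methanol and hydrolytic work-up then gives methyl 3-aryloxy-2-[(tert-butyldimethylsilyloxy)methyl]-4,6-dihydroxy-5-methylbenzoate F4.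
 - Fluoride (HF·pyridine, THF) frees the benzylic alcohol, which lactonizes onto the neighbouring methyl ester to give 18.

2. Step 13. The bulky substrate may not be admitted to the heme channel. One-electron oxidation of the free phenols may compete. The lactol may be oxidized further to the anhydride. The enzyme may discriminate the two hydrogens poorly or in the wrong sense, and the product may racemize by ring opening. The fallback (known chemistry) sets out from 22 and comes back at 23.
 - Acetylation (Ac2O, pyridine) gives the diacetate F5.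
 - Wohl–Ziegler bromination (NBS, AIBN cat., PhCF3, 80 °C) at the phthalide CH2, the C–H bond that is both benzylic and α to the lactone oxygen, gives the racemic 1-bromo diacetate F6.
 - Hydrolysis (aqueous HCl, dioxane, 60 °C) exchanges bromide for hydroxyl and removes both acetates to give the racemic lactol F7.
 - Preparative chromatography on a chiral stationary phase under cold, weakly acidic conditions then gives the R enantiomer 23.

3. Step 6. Two phenoxides may displace both chlorides of one dihalide, the dihalide may self-condense under base, and the hindered, hydrogen-bonded phenoxide may alkylate slowly. The fallback sets out from 7 and comes back at 11, bypassing step 7 as well.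
 - Mitsunobu etherification of 7 with excess 2-methylidenepropane-1,3-diol (PPh3, DIAD, THF) gives tert-butyl 3-(benzyloxy)-2-{[2-(hydroxymethyl)prop-2-en-1-yl]oxy}-4-methoxy-6-methylbenzoate F8.
 - Ozonolysis of the 1,1-disubstituted alkene (O3, CH2Cl2/MeOH, −78 °C, dye end point; then Me2S) gives hydroxyketone 11 directly.

Further compounds
F1 | step 10 | methyl 4-bromo-2-methyl-3-oxobutanoate (racemic) | COC(=O)C(C)C(=O)CBr
F2 | step 10 | methyl 4-[2-(benzyloxy)-6-(tert-butoxycarbonyl)-3-methoxy-5-methylphenoxy]-2-methyl-3-oxobutanoate (racemic) | COC(=O)C(C)C(=O)COc1c(C(=O)OC(C)(C)C)c(C)cc(OC)c1OCc1ccccc1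
F3 | step 10 | tert-butyl 3-(benzyloxy)-4-methoxy-2-{[4-methoxy-3-methyl-2,4-bis(trimethylsilyloxy)buta-1,3-dien-1-yl]oxy}-6-methylbenzoate (alkene geometry not defined) | COC(O[Si](C)(C)C)=C(C)C(O[Si](C)(C)C)=COc1c(C(=O)OC(C)(C)C)c(C)cc(OC)c1OCc1ccccc1
F4 | step 10 | methyl 3-[2-(benzyloxy)-6-(tert-butoxycarbonyl)-3-methoxy-5-methylphenoxy]-2-[(tert-butyldimethylsilyloxy)methyl]-4,6-dihydroxy-5-methylbenzoate | COC(=O)c1c(O)c(C)c(O)c(Oc2c(C(=O)OC(C)(C)C)c(C)cc(OC)c2OCc2ccccc2)c1CO[Si](C)(C)C(C)(C)C
F5 | step 13 | 4,11-diacetoxy-10-methoxy-5,8-dimethyl-1H-isobenzofuro[4,5-b][1,4]benzodioxepine-3,7-dione | COc1cc(C)c2c(c1OC(C)=O)Oc1c(c(C)c(OC(C)=O)c3c1COC3=O)OC2=O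
F6 | step 13 | 4,11-diacetoxy-1-bromo-10-methoxy-5,8-dimethyl-1H-isobenzofuro[4,5-b][1,4]benzodioxepine-3,7-dione (racemic) | COc1cc(C)c2c(c1OC(C)=O)Oc1c(c(C)c(OC(C)=O)c3c1C(Br)OC3=O)OC2=O
F7 | step 13 | 1,4,11-trihydroxy-10-methoxy-5,8-dimethyl-1H-isobenzofuro[4,5-b][1,4]benzodioxepine-3,7-dione (racemic) | COc1cc(C)c2c(c1O)Oc1c(c(C)c(O)c3c1C(O)OC3=O)OC2=O
F8 | step 6 | tert-butyl 3-(benzyloxy)-2-{[2-(hydroxymethyl)prop-2-en-1-yl]oxy}-4-methoxy-6-methylbenzoate | CC(C)(C)OC(=O)c1c(C)cc(OC)c(OCc2ccccc2)c1OCC(=C)CO
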